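## Structural features

The target is a ten-membered carbocycle, numbered here C1 to C10: C1 is the hemiketal carbon, C2 and C3 are the CH2 groups, C4 is the methyl-bearing ether carbon, C5 the vinylic CH, C6 the enol-lactone carbon, C7 the ring carbon of the butenolide, C8 the acyloxy carbon, C9 a CH2 and C10 the methyl-bearing CH. An oxygen bridges C1 and C4, so C1, C2, C3, C4 and that oxygen form a tetrahydrofuran. A butenolide (C6–O–C12(=O)–C11=C7) is fused at C6–C7; C6 also carries the exocyclic C5=C6 enol-lactone bond, and C11 carries the acetoxymethyl carbon C13. C8 bears the (R)-3-chloro-2-hydroxy-2-methylpropanoate. The stereocentres are C1 (S), C4 (R), C8 (R), C10 (R) and C2′ (R) of the ester; C10 stands next to C1 and C8 next to C7, whereas C4 lies across the ring from both. The fragile groups are the hemiketal (ring-chain tautomerism, C10 epimerisable), the cross-conjugated dienyl lactone (acceptor at C5), the allylic C13 acetate (lost by addition–elimination), and the chlorohydrin ester (closes to an epoxide with base). C1 is not an independent problem: with C4–OH, a C1 ketone and a ring-cis C5=C6 bond in place, only the cis-bridged hemiketal can form. The real difficulty is the medium ring with the C4 ether centre set relative to C8 and C10 and with C4 cis to C7 across C5=C6. The key step uses the fact that the carbonyl-level C1 and the C5=C6 alkene are separated by exactly C2, C3 and C4, the pattern left by an oxy-Cope shift, and that C6 already carries the lactone oxygen.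

## Logic of the disconnections

36 is cut at the C8–O acyl bond to 34 and 35. The chlorohydrin ester tolerates neither base nor fluoride-free strong acid, so it goes on last. The forward step must acylate a hindered secondary allylic alcohol without touching the hemiketal hydroxyl or displacing the C13 acetate.

34 is cut at the C13–O acyl bond to 33, and 33 at two O–Si bonds to 32. This leaves one protecting-group pattern for everything before. The forward demand is a primary-over-secondary acetylation.

32 is opened at the C1–O bond of the bridge to 30. This turns the bridged bicycle into a simple ten-membered ketone. The forward step must free the tertiary C4 hydroxyl under conditions that do not ionise the allylic C4–O bond; the hemiketal then closes by itself.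

30 is related to 29 by the geometry of C5=C6 only; no bond is cut. The ring expansion can place C4 only on the side of the lactone oxygen (see the key step), so the ring-cis isomer has to be derived from the ring-trans one. The forward step is an E/Z isomerisation that leaves C4 alone.

29 is cut at C3–C4 while C1–C6 is re-formed, giving 26. This removes the medium ring in one stroke and exchanges the C4 stereocentre for an alkene geometry. The forward [3,3] shift must run through one chair array and must be faster than heterolysis of C1–C6.

26 is traced through 25 to 24 and cut at C4=C5 to 19 and 23; 23 is cut at O–CH2 to 22 and at P–C to 20 and 21. An enol ether of defined geometry is best made by a stereospecific elimination. The demand is that the right diastereomer of 24 can be separated and that the C1 oxygen is masked while alkoxides are formed at C5.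

19 is traced to 18 (aldehyde masked as acetal) and 18 to 16 by removing the C7=C11 double bond. The butenolide is introduced only after C1 is configured, because the flat butenolide would turn the C6 carbon substituent axial and send the vinyl group to the wrong face. The forward step must dehydrogenate the lactone towards C7 only.

16 is traced to 15, which is cut at C1–C2 to 13 and 14. In the cis-fused saturated lactone the C6–O bond is axial, so the addition should occur anti to it. The demand is addition without enolisation at C10.

13 is traced to 12 and 11 (C10–H and C9–H bonds cut) and 11 to 9 (C8–O bond cut). The enone of the carvone ring supplies both the γ-oxygen and, through the new C8 hydroxyl, a handle to direct hydrogen to one face at C10.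

9 is cut at C6–C5 to 7, and 7 at C6–O to 5. Closing the lactone onto C6 first fixes C6–O cis to C7–C11; the one-carbon unit then has only one face left.

5 is traced through 4, 3 and 2 to 1 by oxidation-level changes at C12 and C13. The isopropenyl group supplies C11, C12 and C13; the C7 centre of 1 relays chirality to C6 and C8 and is destroyed in step 12.

## Other disconnections considered

Alternative 1: The cut is C7–C8. In the forward step the vinyl iodide A1 would be taken with CrCl2 and catalytic NiCl2 (zerovalent nickel inserts, trivalent vinylchromium adds to the aldehyde) to the cyclised carbinol A2.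
- In its favour: the ring and the C8 carbinol form together under neutral conditions that tolerate ketone, ester, acetate and ketal. The tetrasubstituted alkene geometry is set beforehand and should be retained. C4 and the C1–O–C4 bridge are already in place.
- Better than the chosen plan on one point: with the bridge present, later enol-lactonisation of the C6 ketone can only give C4 cis to C7, so no alkene isomerisation is needed. It is also more convergent.
- Against it here: a ten-membered ring must close by end-to-end addition of a fully substituted, electron-poor vinyl metal, which calls for high dilution and a large excess of CrCl2. The C8 configuration would rest on macrocyclic control alone. A1 needs a stereodefined tetrasubstituted β-iodoacrylate.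
- Comparison: the chosen plan avoids end-to-end closure and sets C8 on a six-membered ring. Its mechanism is pericyclic, not a polar metal addition. The overall step count is probably equal; the chosen plan is longer in its linear sequence.

Alternative 2: No skeletal bond is cut; the butenolide is traced to the furan A3. In the forward step singlet oxygen would add across C6 and C12, and iPr2NEt would open the endoperoxide by removing the C12 hydrogen to give the hydroxybutenolide A4.
- In its favour: it is a last-stage, near-neutral oxidation. The regiochemistry of the carbonyl is fixed by the single endoperoxide hydrogen.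
- Better than the chosen plan on functional-group tolerance: the chlorohydrin ester, the acetate and the hemiketal can all be present, whereas the chosen key step needs a strong base and full protection.
- Against it here: it forms no ring, so the ten-membered furan A3 still has to be made by some other ring construction. A4 still lacks the C5=C6 bond, and dehydration of a labile C6 hemiketal-type hydroxyl next to the C4 ether must be regio- and geometry-selective.
- Comparison: it solves a smaller part of the problem than the chosen plan. On redox step economy the two are equal, since the chosen plan carries the lactone oxidation level from the start and this one postpones it.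

Alternative 3: The cut is C9–C10, as an alkene, from the eleven-membered sulfone A5. In the forward step α-halogenation in situ (KOH, CCl4, t-BuOH), episulfone closure and loss of SO2 would give the ring-contracted alkene A6.
- In its favour: an eleven-membered thioether is easier to close than a ten-membered carbocycle, and the sulfur extrusion is reliable for medium rings.
- Equal or better on C4: as in Alternative 1, C4 and the oxygen bridge are set before ring closure.
- Against it here: the step makes an alkene where the target has a saturated C9–C10 bond with a stereocentre at C10, so a face-selective hydrogenation of a trisubstituted alkene next to a furan must follow. The C9 carbanion sits β to the C8 silyloxy group and may eliminate it. The furan must still be oxidised as in Alternative 2 and the C5=C6 bond introduced.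
- Comparison: the chosen plan fixes C10 and C8 before the ring is expanded and needs fewer steps after the key step. The mechanisms differ (anionic extrusion against a concerted shift), and both run under strongly basic conditions.

Key step: step 19

Remarks on the chemistry before the steps:
- C11 is formed as an epimer mixture in step 3 and becomes trigonal in step 12; the SMILES of 4–13, 15 and 16 leave it unassigned (4 also leaves C1 unassigned).
- The descriptors of 26 (1R,6S,8R,10R), 30 (4R,8R,10R) and 36 (1S,4R,8R,10R,2′R) were checked against their SMILES.
- Three assignments follow from the stereochemical analysis: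
  - (S)-carvone is the enantiomer needed, because the lactone oxygen is delivered cis and the C8 oxygen trans to the C7 side chain.
  - The vinyl group is added before the butenolide double bond is made.
  - The enol ether must be Z. The butenolide holds C6–O in its own plane, so the only unstrained chair for the shift puts C4 next to the lactone oxygen and gives the ring-trans C5=C6 bond. With that chair the Z enol ether gives 4R, and the E isomer would give 4S. Step 20 then corrects the alkene geometry.
- Numbered reactants are not repeated under reagents.

Step 1
Reactants: 1 (S)-carvone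
Product: 2 (S)-10-hydroxycarvone
Conditions: SeO2 (cat.), t-BuOOH, CH2Cl2, rt
Reagents that add atoms: tert-butyl hydroperoxide, CC(C)(C)OO
Why: Riley-type allylic hydroxylation (ene reaction, then [2,3] shift) should attack the electron-rich 1,1-disubstituted alkene and not the enone alkene, and oxidise its methyl group (C13). The C7 centre is not involved.

Step 2
Reactants: 2 (S)-10-hydroxycarvone
Product: 3 C13 tert-butyldimethylsilyl ether of 2
Conditions: t-BuMe2SiCl, imidazole, DMF, 0 °C to rt
Reagents that add atoms: tert-butyldimethylsilyl chloride, CC(C)(C)[Si](C)(C)Cl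
Why: Standard silylation of a primary allylic alcohol; the ether must survive bases, oxidants and organometallics up to step 22.

Step 3
Reactants: 3 C13 tert-butyldimethylsilyl ether of 2
Product: 4 diol with C1 allylic alcohol and C12 primary alcohol
Conditions: 9-BBN, THF, 0 °C to rt; then NaOH, H2O2, 0 °C
Reagents that add atoms: hydrogen peroxide, OO
Why: Hydroboration–oxidation places boron on the terminal carbon of the 1,1-disubstituted alkene; 9-BBN also reduces the enone carbonyl in the 1,2 sense, which step 4 reverses. The trisubstituted ring alkene is too hindered to react, and the new centres at C1 and C11 are erased later.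

Step 4
Reactants: 4 diol with C1 allylic alcohol and C12 primary alcohol
Product: 5 keto acid with side chain CH(CO2H)(CH2OTBS) on C7
Conditions: TEMPO (cat.), PhI(OAc)2, MeCN/H2O, rt
Reagents that add atoms: water, O
Why: Oxoammonium oxidation should take the primary alcohol through the aldehyde hydrate to the acid and the allylic alcohol back to the enone in one operation. The silyl ether and the ring alkene are inert.

Step 5
Reactants: 5 keto acid with side chain CH(CO2H)(CH2OTBS) on C7
Product: 7 cis-fused keto lactone with C6–O cis to C7–C11, via iodo keto carboxylate 6 (not isolated)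
Conditions: LiN(iPr)2 (2.2 equiv), THF, −78 °C; I2, −78 °C to rt
Reagents that add atoms: none
Why: Kinetic deprotonation of the enone carboxylate occurs at the cross-conjugated α′ carbon C6, and iodine should add anti to the C7 side chain. The carboxylate then displaces iodide with inversion (α-halo ketone substitution, 5-exo-tet), so the new C6–O bond can only be cis to C7–C11.

Step 6
Reactants: 7 cis-fused keto lactone with C6–O cis to C7–C11
Product: 9 C6 dimethoxymethyl keto lactone, via silyl enol ether 8 (not isolated)
Conditions: LiN(iPr)2, Me3SiCl, THF, −78 °C; then HC(OMe)3, Me3SiOTf (cat.), CH2Cl2, −78 °C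
Reagents that add atoms: trimethyl orthoformate, COC(OC)OC
Why: Mukaiyama-type addition of the C1=C6 silyl enol ether to the dimethoxycarbenium ion; the C6 hydrogen, α to ketone and acyloxy oxygen, is the most acidic. The electrophile should enter anti to C7–C11, the only approach that keeps the five-membered lactone cis-fused, so C5 ends trans to C11.

Step 7
Reactants: 9 C6 dimethoxymethyl keto lactone
Product: 11 γ-hydroxy enone with 8R hydroxyl, via silyl dienol ether 10 (not isolated)
Conditions: KN(SiMe3)2, t-BuMe2SiCl, THF, −78 °C; then dimethyldioxirane, acetone/CH2Cl2, −78 to −20 °C; aq. citric acid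
Reagents that add atoms: dimethyldioxirane, CC1(C)OO1
Why: Vinylogous Rubottom oxidation: with C6 quaternary the ketone can enolise only through C8, and the linear dienol ether should be epoxidised at its terminal C8=C9 bond, not at the tetrasubstituted C1=C10 bond. The oxidant should approach anti to the axial lactone oxygen and to C11, which places the hydroxyl trans to C7–C11 (8R).

Step 8
Reactants: 11 γ-hydroxy enone with 8R hydroxyl
Product: 12 saturated ketone with 10R methyl
Conditions: H2 (1 atm), [Ir(cod)(PCy3)(py)]PF6 (cat.), CH2Cl2, rt
Reagents that add atoms: none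
Why: Hydroxyl-directed homogeneous hydrogenation: the cationic iridium centre binds the C8 hydroxyl and delivers hydrogen to that face, so C10–H is cis and the methyl trans to the C8 oxygen (10R). This is the less stable epimer in this ring conformer, so 12 is kept away from base.

Step 9
Reactants: 12 saturated ketone with 10R methyl
Product: 13 C8 tert-butyldimethylsilyl ether of 12
Conditions: t-BuMe2SiCl, imidazole, DMF, rt
Reagents that add atoms: tert-butyldimethylsilyl chloride, CC(C)(C)[Si](C)(C)Cl
Why: Silylation with a weak base avoids both enolisation at C10 and Lewis-acid attack on the acetal.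

Step 10
Reactants: 13 C8 tert-butyldimethylsilyl ether of 12; 14 vinylmagnesium bromide
Product: 15 C1 vinyl carbinol (1R)
Conditions: CeCl3, THF, −78 °C; aq. NH4Cl
Reagents that add atoms: none
Why: Grignard 1,2-addition, with CeCl3 to suppress enolisation at C10 and attack on the lactone. In the cis-fused lactone the C6–O bond and the C10 methyl are both axial on one face of the carbonyl, so vinyl should enter axially from the other face, anti to C6–O (polar Felkin–Anh sense). That gives the hydroxyl cis to the lactone oxygen and vinyl cis to C5.

Step 11
Reactants: 15 C1 vinyl carbinol (1R)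
Product: 16 C1 trimethylsilyl ether of 15
Conditions: 1-(trimethylsilyl)imidazole, CH2Cl2, rt
Reagents that add atoms: 1-(trimethylsilyl)imidazole, C[Si](C)(C)n1ccnc1
Why: A non-acidic silyl donor strong enough for a tertiary alcohol; the ether keeps the C1 oxygen from forming an alkoxide next to the lactone in steps 12 to 17.

Step 12
Reactants: 16 C1 trimethylsilyl ether of 15
Product: 18 butenolide with C7=C11, via selenide 17 (not isolated)
Conditions: LiN(iPr)2, THF, −78 °C; PhSeBr; then H2O2, pyridine, CH2Cl2, 0 °C
Reagents that add atoms: none
Why: Selenenylation of the lactone enolate followed by selenoxide syn-elimination; both C11 epimers give the same enolate, and selenium should enter on the convex face, cis to C7–H. Elimination can run only towards C7, not towards the oxygen-bearing C13, and the flat butenolide then turns the C6 carbon substituent axial.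

Step 13
Reactants: 18 butenolide with C7=C11
Product: 19 C5 aldehyde
Conditions: Me3SiOTf, 2,2′-bipyridyl, CH2Cl2, 0 °C; then H2O
Reagents that add atoms: water, O
Why: Silyl triflate and a pyridine base convert the dimethyl acetal into a pyridinium N,O-acetal, which water hydrolyses to the aldehyde without free acid. The tertiary trimethylsilyl ether and both tert-butyldimethylsilyl ethers should survive.

Step 14
Reactants: 20 diphenylphosphine oxide; 21 acetaldehyde
Product: 22 (1-hydroxyethyl)diphenylphosphine oxide
Conditions: Et3N (cat.), THF, 0 °C to rt
Reagents that add atoms: none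
Why: Pudovik-type addition of the P–H bond to the aldehyde; the racemic centre is lost in step 17.

Step 15
Reactants: 22 (1-hydroxyethyl)diphenylphosphine oxide
Product: 23 [1-(methoxymethoxy)ethyl]diphenylphosphine oxide
Conditions: MeOCH2Cl, iPr2NEt, CH2Cl2, 0 °C to rt
Reagents that add atoms: chloromethyl methyl ether, COCCl
Why: O-Alkylation under mild base, which avoids reversal of step 14.

Step 16
Reactants: 19 C5 aldehyde; 23 [1-(methoxymethoxy)ethyl]diphenylphosphine oxide
Product: 24 β-hydroxy phosphine oxide, Z-competent diastereomer
Conditions: LiN(iPr)2, THF, −78 °C; then AcOH, −78 °C; chromatography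
Reagents that add atoms: none
Why: First stage of a Horner–Wittig olefination: the lithiated α-alkoxy phosphine oxide adds to the non-enolisable aldehyde and the lithium alkoxide does not eliminate, so the diastereomers can be separated. The pair taken on has C6 and OMOM eclipsed when O–C5 and C4–P are syn (one member is drawn; its C4,C5 bis-epimer serves equally). The cold quench prevents silyl migration from the C1 oxygen.

Step 17
Reactants: 24 β-hydroxy phosphine oxide, Z-competent diastereomer
Product: 25 (Z)-enol ether with C1 trimethylsilyl ether
Conditions: KH, THF, 0 °C to rt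
Reagents that add atoms: none
Why: Second stage of the Horner–Wittig olefination: stereospecific syn loss of diphenylphosphinate from the potassium alkoxide fixes OMOM cis to C6.

Step 18
Reactants: 25 (Z)-enol ether with C1 trimethylsilyl ether
Product: 26 cis-vinyl carbinol with (Z)-enol ether on the bicyclic butenolide (1R,6S,8R,10R)
Conditions: Bu4NF, AcOH, THF, −20 °C
Reagents that add atoms: none
Why: Buffered fluoride should cleave the tertiary trimethylsilyl ether far faster than the two tert-butyldimethylsilyl ethers. The buffer spares the enol ether and prevents a free alkoxide from forming before step 19.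

Step 19
Reactants: 26 cis-vinyl carbinol with (Z)-enol ether on the bicyclic butenolide (1R,6S,8R,10R)
Product: 29 ten-membered keto ylidene-butenolide (4R,5Z) with C4 OMOM, via potassium alkoxide 27 (not isolated), via potassium enolate 28 (not isolated)
Conditions: KN(SiMe3)2, 18-crown-6, THF, −78 to −40 °C; then AcOH, −78 °C
Reagents that add atoms: none
Why: Deprotonation gives the crown-separated alkoxide 27, in which C3 bonds to C4 while C1–C6 breaks in a concerted suprafacial [3,3] shift; the closest known reaction type is the anionic oxy-Cope ring expansion of cis-1-vinyl-2-alkenylcyclohexanols to cyclodec-5-enones. The ten-membered ring is not closed end to end but arises by four-atom ring expansion, the C3–C4 bond joining the termini of two alkenyl groups already held cis on the six-membered ring. The butenolide keeps C6–O in its own plane, so on the chair cyclohexane the C6 alkenyl group is axial and the vinyl group equatorial and directed away from C7; the only unstrained chair array of C3, C2, C1, C6, C5 and C4 then has the lactone oxygen axial, C7 equatorial, the alkoxide oxygen equatorial and C10 axial. C4 therefore ends next to the lactone oxygen, so the C5=C6 bond forms ring-trans (5Z) and enolate 28 has C10 cis to C3. The new centre C4 is controlled by the C6 configuration, which fixes the face of the lactone plane on which C1 leaves and C3 arrives, together with the Z enol ether (OMOM inside and axial, methyl outside and equatorial); this should give 4R. A chair with C7 axial would give the ring-cis alkene directly, but it needs a twisted cyclohexane and presses the inner C4 substituent against C8, so it is not relied on. The selectivity needed is shift over heterolysis of C1–C6 (retro-vinylogous aldol to a 2-oxyfuran anion) and over attack of the alkoxide on the lactone carbonyl; the ground-state alignment of C1–C6 with both π systems, the naked alkoxide and the low temperature should secure it. Protonation of 28 at C2 with acetic acid at −78 °C leaves C10 untouched.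

Step 20
Reactants: 29 ten-membered keto ylidene-butenolide (4R,5Z) with C4 OMOM
Product: 30 ten-membered keto ylidene-butenolide (4R,5E) with C4 OMOM
Conditions: thioxanthen-9-one (cat.), 405 nm light, MeCN, rt
Reagents that add atoms: none
Why: Triplet-sensitised E/Z isomerisation of a γ-ylidene butenolide by energy transfer. The isomer with C4 next to C7 and C8 is twisted out of conjugation, should accept energy less well and so accumulate; in the ten-membered ring it is also the cis cycloalkene. C4 is not involved.

Step 21
Reactants: 30 ten-membered keto ylidene-butenolide (4R,5E) with C4 OMOM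
Product: 32 1,4-epoxy hemiketal with C8 and C13 silyl ethers, via hydroxy ketone 31 (not isolated)
Conditions: Me2BBr, CH2Cl2, −78 °C; then THF, aq. NaHCO3
Reagents that add atoms: none
Why: Lewis-acid cleavage of the methoxymethyl acetal at −78 °C (bromomethyl ether, hydrolysed on work-up) avoids ionising the allylic C4–O bond. The freed C4 hydroxyl adds to the C1 ketone across the ring, and only the cis-bridged hemiketal (1S) is geometrically possible.

Step 22
Reactants: 32 1,4-epoxy hemiketal with C8 and C13 silyl ethers
Product: 33 hemiketal triol with free C8 and C13 hydroxyls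
Conditions: HF·pyridine, pyridine, THF, 0 °C to rt
Reagents that add atoms: none
Why: Buffered fluoride desilylation; the weakly acidic, non-nucleophilic medium should spare the dienyl lactone and the hemiketal.

Step 23
Reactants: 33 hemiketal triol with free C8 and C13 hydroxyls
Product: 34 C13 acetate
Conditions: Ac2O (1.05 equiv), 2,4,6-collidine, CH2Cl2, −20 °C
Reagents that add atoms: acetic anhydride, CC(=O)OC(C)=O
Why: Kinetic acetylation with a hindered base should select the primary allylic hydroxyl over the hindered secondary C8 hydroxyl and the tertiary hemiketal hydroxyl.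

Step 24
Reactants: 34 C13 acetate; 35 (R)-3-chloro-2-hydroxy-2-methylpropanoic acid
Product: 36 target (CNP0414417.2)
Conditions: EDC·HCl, DMAP (cat.), CH2Cl2, 0 °C
Reagents that add atoms: none
Why: Steglich-type carbodiimide esterification of the one remaining secondary alcohol; the tertiary hydroxyls of the acid and of the hemiketal are too hindered to compete. The cold, weakly basic medium should avoid epoxide closure of the chlorohydrin and loss of the C13 acetate, and the C2′ centre is not involved.

## Compound list

1 | (S)-carvone, (5S)-2-methyl-5-(prop-1-en-2-yl)cyclohex-2-en-1-one | CC1=CC[C@@H](CC1=O)C(C)=C | starting material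
2 | (S)-10-hydroxycarvone, carvone with the isopropenyl methyl (C13) hydroxylated | CC1=CC[C@@H](CC1=O)C(=C)CO | intermediate
3 | C13 tert-butyldimethylsilyl ether of 2 | CC1=CC[C@@H](CC1=O)C(=C)CO[Si](C)(C)C(C)(C)C | intermediate
4 | diol: C1 allylic alcohol, C7 side chain CH(CH2OH)(CH2OTBS), C1 and C11 epimer mixture | CC1=CC[C@@H](CC1O)C(CO)CO[Si](C)(C)C(C)(C)C | intermediate
5 | keto acid: enone restored, C7 side chain CH(CO2H)(CH2OTBS), C11 epimers | CC1=CC[C@@H](CC1=O)C(CO[Si](C)(C)C(C)(C)C)C(=O)O | intermediate
6 | lithium carboxylate of the 6-iodo keto acid, iodine trans to the C7 side chain (not isolated) | CC1=CC[C@@H]([C@@H](I)C1=O)C(CO[Si](C)(C)C(C)(C)C)C(=O)[O-].[Li+] | intermediate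
7 | cis-fused keto lactone: 12,6-lactone with C6–H, C6–O cis to C7–C11, C1 enone retained, C11 epimers | CC(C)(C)[Si](C)(C)OCC1[C@H]2CC=C(C)C(=O)[C@H]2OC1=O | intermediate
8 | C1 trimethylsilyl enol ether (C1=C6) of 7 (not isolated) | CC(C)(C)[Si](C)(C)OCC1[C@H]2CC=C(C)C(O[Si](C)(C)C)=C2OC1=O | intermediate
9 | C6 dimethoxymethyl keto lactone: C6 quaternary, lactone O cis and CH(OMe)2 (C5) trans to C7–C11 | CC(C)(C)[Si](C)(C)OCC1[C@H]2CC=C(C)C(=O)[C@@]2(C(OC)OC)OC1=O | intermediate
10 | C1 tert-butyldimethylsilyl dienol ether (C1=C10, C8=C9) of 9 (not isolated) | CC(C)(C)[Si](C)(C)OCC1[C@H]2C=CC(C)=C(O[Si](C)(C)C(C)(C)C)[C@@]2(C(OC)OC)OC1=O | intermediate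
11 | γ-hydroxy enone: 9 with 8R hydroxyl trans to C7–C11 | CC(C)(C)[Si](C)(C)OCC1[C@H]2[C@H](O)C=C(C)C(=O)[C@@]2(C(OC)OC)OC1=O | intermediate
12 | saturated ketone: 11 with C9–C10 reduced, 10R methyl cis to the lactone oxygen | CC(C)(C)[Si](C)(C)OCC1[C@H]2[C@H](O)C[C@@H](C)C(=O)[C@@]2(C(OC)OC)OC1=O | intermediate
13 | C8 tert-butyldimethylsilyl ether of 12 | CC(C)(C)[Si](C)(C)OCC1[C@H]2[C@H](O[Si](C)(C)C(C)(C)C)C[C@@H](C)C(=O)[C@@]2(C(OC)OC)OC1=O | intermediate
14 | vinylmagnesium bromide | C=C[Mg]Br | starting material
15 | C1 vinyl carbinol (1R): hydroxyl cis to the lactone oxygen, vinyl cis to C5 | CC(C)(C)[Si](C)(C)OCC1[C@H]2[C@H](O[Si](C)(C)C(C)(C)C)C[C@@H](C)[C@](O)(C=C)[C@@]2(C(OC)OC)OC1=O | intermediate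
16 | C1 trimethylsilyl ether of 15 | CC(C)(C)[Si](C)(C)OCC1[C@H]2[C@H](O[Si](C)(C)C(C)(C)C)C[C@@H](C)[C@](O[Si](C)(C)C)(C=C)[C@@]2(C(OC)OC)OC1=O | intermediate
17 | C11 phenylselenide of 16, selenium cis to C7–H (not isolated) | CC(C)(C)[Si](C)(C)OC[C@@]1([Se]c3ccccc3)[C@H]2[C@H](O[Si](C)(C)C(C)(C)C)C[C@@H](C)[C@](O[Si](C)(C)C)(C=C)[C@@]2(C(OC)OC)OC1=O | intermediate
18 | bicyclic butenolide (C7=C11) with C6 CH(OMe)2, C1 OTMS and vinyl, C8 and C13 OTBS | CC(C)(C)[Si](C)(C)OCC1=C2[C@H](O[Si](C)(C)C(C)(C)C)C[C@@H](C)[C@](O[Si](C)(C)C)(C=C)[C@@]2(C(OC)OC)OC1=O | intermediate
19 | C5 aldehyde of 18 | CC(C)(C)[Si](C)(C)OCC1=C2[C@H](O[Si](C)(C)C(C)(C)C)C[C@@H](C)[C@](O[Si](C)(C)C)(C=C)[C@@]2(C=O)OC1=O | intermediate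
20 | diphenylphosphine oxide | O=[PH](c1ccccc1)c1ccccc1 | starting material
21 | acetaldehyde | CC=O | starting material
22 | (1-hydroxyethyl)diphenylphosphine oxide, racemic | CC(O)P(=O)(c1ccccc1)c1ccccc1 | intermediate
23 | [1-(methoxymethoxy)ethyl]diphenylphosphine oxide, racemic | CC(OCOC)P(=O)(c1ccccc1)c1ccccc1 | intermediate
24 | β-hydroxy phosphine oxide: C5 carbinol, C4 bearing P(O)Ph2, CH3 and OMOM; diastereomer with C6 and OMOM eclipsed when O–C5 and C4–P are syn | CC(C)(C)[Si](C)(C)OCC1=C2[C@H](O[Si](C)(C)C(C)(C)C)C[C@@H](C)[C@](O[Si](C)(C)C)(C=C)[C@@]2([C@H](O)[C@@](C)(OCOC)P(=O)(c3ccccc3)c3ccccc3)OC1=O | intermediate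
25 | (Z)-enol ether C5=C4(CH3)OMOM, OMOM cis to C6, with C1 trimethylsilyl ether | CC(C)(C)[Si](C)(C)OCC1=C2[C@H](O[Si](C)(C)C(C)(C)C)C[C@@H](C)[C@](O[Si](C)(C)C)(C=C)[C@@]2(/C=C(/C)OCOC)OC1=O | intermediate
26 | key-step precursor: (1R,6S,8R,10R) cis-1-vinyl-2-alkenylcyclohexanol on the bicyclic butenolide, (Z)-MOM enol ether | CC(C)(C)[Si](C)(C)OCC1=C2[C@H](O[Si](C)(C)C(C)(C)C)C[C@@H](C)[C@](O)(C=C)[C@@]2(/C=C(/C)OCOC)OC1=O | intermediate
27 | potassium alkoxide of 26 (not isolated) | CC(C)(C)[Si](C)(C)OCC1=C2[C@H](O[Si](C)(C)C(C)(C)C)C[C@@H](C)[C@]([O-])(C=C)[C@@]2(/C=C(/C)OCOC)OC1=O.[K+] | intermediate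
28 | ten-membered potassium enolate (C1=C2, C10 cis to C3) with ring-trans C5=C6 (not isolated) | CC(C)(C)[Si](C)(C)OCC1=C2/C(=C/[C@](C)(OCOC)C/C=C(/[O-])[C@H](C)C[C@H]2O[Si](C)(C)C(C)(C)C)OC1=O.[K+] | intermediate
29 | ten-membered keto ylidene-butenolide (4R,5Z,8R,10R): C4 cis to the lactone oxygen (ring-trans), C4 OMOM | CC(C)(C)[Si](C)(C)OCC1=C2/C(=C/[C@](C)(OCOC)CCC(=O)[C@H](C)C[C@H]2O[Si](C)(C)C(C)(C)C)OC1=O | intermediate
30 | ten-membered keto ylidene-butenolide (4R,5E,8R,10R): C4 cis to C7 (ring-cis), C4 OMOM | CC(C)(C)[Si](C)(C)OCC1=C2/C(=C\[C@](C)(OCOC)CCC(=O)[C@H](C)C[C@H]2O[Si](C)(C)C(C)(C)C)OC1=O | intermediate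
31 | C4 hydroxy C1 ketone from 30 (not isolated) | CC(C)(C)[Si](C)(C)OCC1=C2/C(=C\[C@](C)(O)CCC(=O)[C@H](C)C[C@H]2O[Si](C)(C)C(C)(C)C)OC1=O | intermediate
32 | 1,4-epoxy hemiketal (1S,4R,8R,10R) with C8 and C13 tert-butyldimethylsilyl ethers | CC(C)(C)[Si](C)(C)OCC1=C2/C(=C\[C@@]3(C)CC[C@](O)(O3)[C@H](C)C[C@H]2O[Si](C)(C)C(C)(C)C)OC1=O | intermediate
33 | hemiketal triol with free C8 and C13 hydroxyls | OCC1=C2/C(=C\[C@@]3(C)CC[C@](O)(O3)[C@H](C)C[C@H]2O)OC1=O | intermediate
34 | C13 acetate of 33 | CC(=O)OCC1=C2/C(=C\[C@@]3(C)CC[C@](O)(O3)[C@H](C)C[C@H]2O)OC1=O | intermediate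
35 | (R)-3-chloro-2-hydroxy-2-methylpropanoic acid | O=C(O)[C@@](C)(O)CCl | starting material
36 | CNP0414417.2 (1S,4R,8R,10R,2′R; 5E) | CC(=O)OCC1=C2/C(=C\[C@@]3(C)CC[C@](O)(O3)[C@H](C)C[C@H]2OC(=O)[C@@](C)(O)CCl)OC1=O | target

## Step count and least certain steps

Total step count: 24 (steps 1–13 and 16–24 on the main line, steps 14 and 15 for the phosphine oxide). Longest linear sequence: 22 steps, from 1 to 36.

Step 19 (key step). What may go wrong is heterolysis of the C1–C6 bond in the alkoxide, because the departing C6 carbanion is an aromatic 2-oxyfuran anion; the tethered vinyl ketone would then re-close without stereocontrol. Acyl transfer from the C6 oxygen to the C1 oxygen is the second risk. Fallback: start from 25 and heat the silyl ether itself (o-dichlorobenzene, about 170 °C, N,O-bis(trimethylsilyl)acetamide as acid scavenger). This neutral silyloxy variant of the same shift has no alkoxide, so neither fragmentation nor acyl transfer can occur, and it should give the ten-membered trimethylsilyl enol ether F1. Buffered Bu4NF/AcOH then frees the ketone and rejoins the route at 29.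

Step 20. The photostationary mixture may stay rich in the ring-trans isomer, or the dienyl lactone may undergo other photoreactions, because without the oxygen bridge nothing pulls the equilibrium. Fallback: start from 29, cleave the methoxymethyl ether first (Me2BBr, −78 °C) to the ring-trans hydroxy ketone F2, then equilibrate the C5=C6 geometry with a nucleophilic catalyst (PBu3, 10 mol %, THF). Reversible 1,6-addition at C5 through the 2-oxyfuran anion allows rotation, and only the ring-cis isomer can close the C1–O–C4 bridge, so the hemiketal acts as the sink. The route is rejoined at 32.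

Step 16. Poor diastereoselection is likely, because the aldehyde face and the configuration at the phosphorus-bearing carbon are set independently, so the Z-competent pair may be the minor one. Silyl migration from the C1 oxygen to the new alkoxide is a second risk. Fallback: start from the unwanted adducts formed from 19 and 23 and oxidise them (DMP, NaHCO3) to the β-keto phosphine oxide F3. Reduce F3 with NaBH4/CeCl3 (MeOH, −78 °C) or, for the opposite sense, with Zn(BH4)2; hydride delivery is steered by the adjacent C4 centre, so both C4 epimers converge on one relative C4/C5 configuration. The reductant is chosen to give the Z-competent pair, and the route is rejoined at 24.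

Step 13. The acetal may fail to ionise, since it is neopentyl and flanked by the acyloxy-bearing C6. Fallback: start from 18 and hydrolyse with aqueous trifluoroacetic acid (CH2Cl2, 0 °C). This removes the tertiary trimethylsilyl ether as well and gives the hydroxy aldehyde F4; 1-(trimethylsilyl)imidazole then restores the silyl ether and rejoins the route at 19.

Step 10. Addition on the wrong face, or enolisation with loss of the C10 configuration, may occur if the ketone reacts through a conformer other than the one with axial C6–O. Fallback: start from 13 and methylenate the ketone without base (Zn, CH2Br2, TiCl4) to F5. Epoxidise F5 with mCPBA/NaHCO3; the electrophile uses the face the nucleophile preferred, which puts the oxygen on the required side in the spiro-epoxide F6. Open F6 at its CH2 group with dimethylsulfonium methylide (Me3S+ I−, n-BuLi, THF); loss of dimethyl sulfide gives the one-carbon-homologated allylic alcohol and rejoins the route at 15.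

Step 7. Oxidation at C10 through the enol-ether double bond may compete, as may enolisation of the lactone with loss of the C13 silyloxy group. Fallback: start from 9 and deconjugate the enone by kinetic α-protonation of its potassium dienolate (KN(SiMe3)2, then AcOH, −78 °C) to the β,γ-enone F7. Epoxidise the isolated C8=C9 bond with mCPBA anti to C11 to give F8. A mild base (DBU, CH2Cl2) then opens the β,γ-epoxy ketone by enolisation at C10 and rejoins the route at 11.

## Further compounds

F1 | step 19 | ten-membered C1 trimethylsilyl enol ether with ring-trans C5=C6 | CC(C)(C)[Si](C)(C)OCC1=C2/C(=C/[C@](C)(OCOC)C/C=C(/O[Si](C)(C)C)[C@H](C)C[C@H]2O[Si](C)(C)C(C)(C)C)OC1=O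
F2 | step 20 | ring-trans C4 hydroxy C1 ketone | CC(C)(C)[Si](C)(C)OCC1=C2/C(=C/[C@](C)(O)CCC(=O)[C@H](C)C[C@H]2O[Si](C)(C)C(C)(C)C)OC1=O
F3 | step 16 | C5 ketone β-keto phosphine oxide, C4 epimers | CC(C)(C)[Si](C)(C)OCC1=C2[C@H](O[Si](C)(C)C(C)(C)C)C[C@@H](C)[C@](O[Si](C)(C)C)(C=C)[C@@]2(C(=O)C(C)(OCOC)P(=O)(c3ccccc3)c3ccccc3)OC1=O
F4 | step 13 | C1 hydroxy C5 aldehyde on the bicyclic butenolide | CC(C)(C)[Si](C)(C)OCC1=C2[C@H](O[Si](C)(C)C(C)(C)C)C[C@@H](C)[C@](O)(C=C)[C@@]2(C=O)OC1=O
F5 | step 10 | C1 exocyclic methylene analogue of 13 | CC(C)(C)[Si](C)(C)OCC1[C@H]2[C@H](O[Si](C)(C)C(C)(C)C)C[C@@H](C)C(=C)[C@@]2(C(OC)OC)OC1=O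
F6 | step 10 | C1 spiro-epoxide, oxygen cis to the lactone oxygen | CC(C)(C)[Si](C)(C)OCC1[C@H]2[C@H](O[Si](C)(C)C(C)(C)C)C[C@@H](C)[C@]3(CO3)[C@@]2(C(OC)OC)OC1=O
F7 | step 7 | β,γ-enone (C8=C9) isomer of 9, C10 epimers | CC(C)(C)[Si](C)(C)OCC1[C@H]2C=CC(C)C(=O)[C@@]2(C(OC)OC)OC1=O
F8 | step 7 | C8,C9 epoxide of F7, oxygen trans to C7–C11 | CC(C)(C)[Si](C)(C)OCC1[C@H]2[C@@H]3O[C@@H]3C(C)C(=O)[C@@]2(C(OC)OC)OC1=O
A1 | alternative 1 | acyclic C6 keto β-iodoacrylate with C8 aldehyde and C1/C4 methyl ketal | CC(=O)OC/C(C(=O)OC)=C(\I)C(=O)C[C@@]1(C)CC[C@](OC)(O1)[C@H](C)CC=O
A2 | alternative 1 | ten-membered C6 keto ester with 8R carbinol | CC(=O)OC/C(C(=O)OC)=C1/C(=O)C[C@@]3(C)CC[C@](OC)(O3)[C@H](C)C[C@H]1O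
A3 | alternative 2 | fully elaborated furanogermacrane with hemiketal, C13 acetate and C8 ester | CC(=O)OCc1coc2c1[C@H](OC(=O)[C@@](C)(O)CCl)C[C@@H](C)[C@]3(O)CC[C@@](C)(O3)C2
A4 | alternative 2 | 6-hydroxy-5,6-dihydro target, C6 unassigned | CC(=O)OCC1=C2C(O)(C[C@@]3(C)CC[C@](O)(O3)[C@H](C)C[C@H]2OC(=O)[C@@](C)(O)CCl)OC1=O
A5 | alternative 3 | eleven-membered sulfone bridging C9 and C10, furan and methyl ketal in place, C10 unassigned | CC1S(=O)(=O)C[C@@H](O[Si](C)(C)C(C)(C)C)c2c(CO[Si](C)(C)C(C)(C)C)coc2C[C@@]3(C)CC[C@]1(OC)O3
A6 | alternative 3 | ten-membered ring-cis C9=C10 alkene with furan and methyl ketal | C/C1=C/[C@@H](O[Si](C)(C)C(C)(C)C)c2c(CO[Si](C)(C)C(C)(C)C)coc2C[C@@]3(C)CC[C@]1(OC)O3
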